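**Strategy.** The quinone ring of the 2-hydroxy-3-alkyl-1,4-naphthoquinone is disconnected at C1–C2 and C4–C4a. Both bonds form in one operation in a photochemical ketene–ynol ether benzannulation. α-Diazoacetophenone rearranges (Wolff, phenyl shift) to phenylketene, which adds to a siloxyalkyne (making C1–C2 and also C3–C4). The cyclobutenone then opens and its ketene carbon closes on the ortho carbon (C4–C4a). The precursors, a diazoketone and an ynol silyl ether, contain no naphthalene. The step exploits the 1,3-relationship of the C2 and C4 oxygens across the alkylated C3: the resulting 1,3-dioxygenated naphthalene autoxidises at C1 to the hydroxyquinone. Cross-metathesis of a methacrylate ester with an (R)-dienol completes the side chain.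

Key step: step 5

Remark: atom numbers are those of the naphthoquinone (C1=O next to C2–OH, C3 bearing the side chain, C4=O, ring-fusion carbons C4a and C8a). The carbinol centre of the target is (R) and is taken from commercial (R)-but-3-yn-2-ol.

Step 1
Reactants: 1 methyl isobutyrate; 2 propargyl bromide
Product: 4 methyl 2,2-dimethylpent-4-ynoate, via lithium ester enolate 3 (not isolated)
Conditions: LiN(iPr)2, THF, −78 °C; then 2, −78 °C → rt
Reagents that add atoms: none
Why: SN2 alkylation of the fully substituted lithium ester enolate by the reactive propargylic bromide should set up the quaternary carbon; no stereocentre is formed.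

Step 2
Reactants: 4 methyl 2,2-dimethylpent-4-ynoate
Product: 5 2,2-dimethylpent-4-yn-1-ol
Conditions: LiAlH4, Et2O, 0 °C → rt; H2O/NaOH work-up
Reagents that add atoms: none
Why: Hydride reduction of the ester should give the neopentyl alcohol and leave the isolated terminal alkyne untouched.

Step 3
Reactants: 5 2,2-dimethylpent-4-yn-1-ol
Product: 8 4,4-dimethyl-1,5-bis(triisopropylsilyloxy)pent-1-yne, via dilithium acetylide alkoxide 6 (not isolated), via dilithium ynolate alkoxide 7 (not isolated)
Conditions: n-BuLi (2 equiv), THF, −78 °C; LiOOtBu (from tBuOOH and LiN(SiMe3)2), −78 → 0 °C; iPr3SiOTf (excess), −78 → 0 °C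
Reagents that add atoms: tert-butyl hydroperoxide CC(C)(C)OO; triisopropylsilyl trifluoromethanesulfonate CC(C)[Si](OS(=O)(=O)C(F)(F)F)(C(C)C)C(C)C
Why: Oxygen transfer from LiOOtBu to the lithium acetylide (Julia ynolate synthesis, the Kozmin route to siloxyalkynes) followed by O-silylation of both lithium oxygen centres should give the ynol silyl ether and the alkyl silyl ether in one pot.

Step 4
Reactants: 9 benzoyl chloride; 10 (trimethylsilyl)diazomethane
Product: 11 2-diazo-1-phenylethan-1-one
Conditions: MeCN/THF, 0 °C → rt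
Reagents that add atoms: none
Why: C-acylation of the silyl diazomethane by the acid chloride with loss of the silyl group as Me3SiCl (Arndt–Eistert-type diazoketone synthesis) should give the α-diazoketone.

Step 5
Reactants: 11 2-diazo-1-phenylethan-1-one; 8 4,4-dimethyl-1,5-bis(triisopropylsilyloxy)pent-1-yne
Product: 15 2-[2,2-dimethyl-3-(triisopropylsilyloxy)propyl]-3-(triisopropylsilyloxy)naphthalen-1-ol, via phenylketene 12 (not isolated), via 4-phenylcyclobutenone 13 (not isolated), via dienylketene 14 (not isolated)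
Conditions: hν (254 nm, low-pressure mercury lamp), ClCH2CH2Cl, rt; then 80 °C
Reagents that add atoms: none
Why: Photolysis expels N2 and triggers a Wolff rearrangement (1,2-phenyl shift) to phenylketene 12, which undergoes a [2+2] cycloaddition with the electron-rich ynol silyl ether 8 to cyclobutenone 13; heating opens 13 by 4π-electrocyclic cleavage to dienylketene 14, whose 6π-electrocyclic closure on an ortho carbon of the phenyl ring and tautomerisation give the naphthol. The closest known reaction type is the Danheiser photochemical aromatic annulation of aryl diazomethyl ketones with siloxyalkynes. The transient four-membered ring is closed by [2+2] cycloaddition, which makes C1–C2 and C3–C4, and the six-membered ring (C1 to C4, C4a, C8a) by disrotatory 6π-electrocyclisation of the ketene carbon C4 on to C4a. No stereocentre is formed. The regiochemistry needed (alkyl chain next to the ketene-derived C–OH, siloxy group next to the benzylic CH) is secured by the polarisation of the ynol ether, whose alkyl-bearing β-carbon attacks the ketene carbonyl carbon. Ketene dimerisation is held back by its low stationary concentration, ring opening of 13 is reversible so that only the isomer with phenyl turned inward is drained by cyclisation, and the two ortho positions of phenyl are equivalent.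

Step 6
Reactants: 15 2-[2,2-dimethyl-3-(triisopropylsilyloxy)propyl]-3-(triisopropylsilyloxy)naphthalen-1-ol
Product: 17 2-hydroxy-3-(3-hydroxy-2,2-dimethylpropyl)naphthalene-1,4-dione, via naphthalene-1,3-diol 16 (not isolated)
Conditions: Bu4NF, THF, 0 °C → rt; then O2, rt; aq. HCl
Reagents that add atoms: dioxygen O=O
Why: Fluoride cleaves both silyl ethers, and the electron-rich 2-alkylnaphthalene-1,3-diolate should be autoxidised by O2 at its free C1–H position to the 2-hydroxy-1,4-quinone, the classical naphthoresorcinol-to-hydroxynaphthoquinone oxidation.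

Step 7
Reactants: 17 2-hydroxy-3-(3-hydroxy-2,2-dimethylpropyl)naphthalene-1,4-dione; 18 methacrylic anhydride
Product: 20 3-(3-hydroxy-1,4-dioxo-1,4-dihydronaphthalen-2-yl)-2,2-dimethylpropyl methacrylate, via bis-methacrylate 19 (not isolated)
Conditions: 18 (excess), Et3N, DMAP (cat.), CH2Cl2, 0 °C → rt; then NaHCO3, THF/H2O, rt
Reagents that add atoms: none
Why: DMAP-catalysed acyl transfer (Steglich-type acylation) esterifies the neopentyl alcohol, and the enol ester formed at the acidic quinone hydroxyl is a vinylogous mixed anhydride that should be hydrolysed selectively by aqueous bicarbonate.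

Step 8
Reactants: 21 (R)-but-3-yn-2-ol; 22 but-3-en-1-ylmagnesium bromide
Product: 24 (R)-3-methylidenehept-6-en-2-ol, via magnesium alkoxide chelate 23 (not isolated)
Conditions: 22 (3 equiv), CuI (10 mol%), Et2O/THF, −10 °C → rt; then H2O
Reagents that add atoms: none
Why: Copper-catalysed anti-carbomagnesiation of the propargylic alkoxide (Duboudin reaction) should deliver the butenyl group to the alkyne carbon next to the carbinol through a five-membered magnesium chelate; the (R) centre of 21 is not touched.

Step 9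
Reactants: 20 3-(3-hydroxy-1,4-dioxo-1,4-dihydronaphthalen-2-yl)-2,2-dimethylpropyl methacrylate; 24 (R)-3-methylidenehept-6-en-2-ol
Product: 25 Rhinacanthin I
Conditions: 24 (3 equiv), second-generation Hoveyda–Grubbs catalyst (H2IMes)Cl2Ru=CH(C6H4-2-OiPr) (cat.), CH2Cl2, 40 °C, argon sparge
Reagents that add atoms: none
Why: Olefin cross-metathesis of the terminal alkene with the methacrylate should give the trisubstituted enoate as the favoured (E) isomer, while the hindered 1,1-disubstituted allylic alkene and the electron-poor quinone double bond should not react; the carbinol centre is unaffected.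

**Compound list**

1 | methyl isobutyrate | COC(=O)C(C)C | starting material
2 | propargyl bromide (3-bromoprop-1-yne) | BrCC#C | starting material
3 | lithium 1-methoxy-2-methylprop-1-en-1-olate (lithium ester enolate) | COC(O[Li])=C(C)C | intermediate
4 | methyl 2,2-dimethylpent-4-ynoate | COC(=O)C(C)(C)CC#C | intermediate
5 | 2,2-dimethylpent-4-yn-1-ol | OCC(C)(C)CC#C | intermediate
6 | lithium 5-lithio-2,2-dimethylpent-4-yn-1-olate (dilithium acetylide alkoxide) | [Li]C#CCC(C)(C)CO[Li] | intermediate
7 | dilithium 4,4-dimethylpent-1-yne-1,5-diolate (dilithium ynolate alkoxide) | [Li]OC#CCC(C)(C)CO[Li] | intermediate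
8 | 4,4-dimethyl-1,5-bis(triisopropylsilyloxy)pent-1-yne | CC(C)[Si](OCC(C)(C)CC#CO[Si](C(C)C)(C(C)C)C(C)C)(C(C)C)C(C)C | intermediate
9 | benzoyl chloride | O=C(Cl)c1ccccc1 | starting material
10 | (trimethylsilyl)diazomethane | C[Si](C)(C)C=[N+]=[N-] | starting material
11 | 2-diazo-1-phenylethan-1-one | [N-]=[N+]=CC(=O)c1ccccc1 | intermediate
12 | phenylketene (2-phenylethen-1-one) | O=C=Cc1ccccc1 | intermediate
13 | 2-[2,2-dimethyl-3-(triisopropylsilyloxy)propyl]-4-phenyl-3-(triisopropylsilyloxy)cyclobut-2-en-1-one | O=C1C(CC(C)(C)CO[Si](C(C)C)(C(C)C)C(C)C)=C(O[Si](C(C)C)(C(C)C)C(C)C)C1c1ccccc1 | intermediate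
14 | (3E)-2-[2,2-dimethyl-3-(triisopropylsilyloxy)propyl]-4-phenyl-3-(triisopropylsilyloxy)buta-1,3-dien-1-one (dienylketene, phenyl cis to the ketene-bearing carbon) | O=C=C(CC(C)(C)CO[Si](C(C)C)(C(C)C)C(C)C)/C(O[Si](C(C)C)(C(C)C)C(C)C)=C\c1ccccc1 | intermediate
15 | 2-[2,2-dimethyl-3-(triisopropylsilyloxy)propyl]-3-(triisopropylsilyloxy)naphthalen-1-ol | Oc1c(CC(C)(C)CO[Si](C(C)C)(C(C)C)C(C)C)c(O[Si](C(C)C)(C(C)C)C(C)C)cc2ccccc12 | intermediate
16 | 2-(3-hydroxy-2,2-dimethylpropyl)naphthalene-1,3-diol | OCC(C)(C)Cc1c(O)cc2ccccc2c1O | intermediate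
17 | 2-hydroxy-3-(3-hydroxy-2,2-dimethylpropyl)naphthalene-1,4-dione | OCC(C)(C)CC1=C(O)C(=O)c2ccccc2C1=O | intermediate
18 | methacrylic anhydride | C=C(C)C(=O)OC(=O)C(C)=C | starting material
19 | 3-[3-(methacryloyloxy)-1,4-dioxo-1,4-dihydronaphthalen-2-yl]-2,2-dimethylpropyl methacrylate | C=C(C)C(=O)OCC(C)(C)CC1=C(OC(=O)C(C)=C)C(=O)c2ccccc2C1=O | intermediate
20 | 3-(3-hydroxy-1,4-dioxo-1,4-dihydronaphthalen-2-yl)-2,2-dimethylpropyl methacrylate | C=C(C)C(=O)OCC(C)(C)CC1=C(O)C(=O)c2ccccc2C1=O | intermediate
21 | (R)-but-3-yn-2-ol | C#C[C@@H](C)O | starting material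
22 | but-3-en-1-ylmagnesium bromide | C=CCC[Mg]Br | starting material
23 | (5R)-3-(but-3-en-1-yl)-5-methyl-2,5-dihydro-1,2-oxamagnesole (alkenylmagnesium alkoxide chelate) | C=CCCC1=C[Mg]O[C@@H]1C | intermediate
24 | (R)-3-methylidenehept-6-en-2-ol | C=CCCC(=C)[C@@H](C)O | intermediate
25 | Rhinacanthin I | C=C(CC/C=C(\C)C(=O)OCC(C)(C)CC1=C(O)C(=O)c2ccccc2C1=O)[C@@H](C)O | target

**Step count.** Total: 9 steps. Longest linear sequence: 7 steps (steps 1, 2, 3, 5, 6, 7, 9).

**Steps most likely to fail**

Step 5. The photogenerated ketene may dimerise, or the ynol silyl ether may degrade under irradiation, faster than the [2+2] addition; the dienylketene may also fail to close. The fallback is a chromium carbene benzannulation (Dötz reaction) with late hydroxylation; it sets out from 5 and comes back at 17. Alcohol 5 is acetylated (Ac2O, pyridine) to 2,2-dimethylpent-4-yn-1-yl acetate F1. Pentacarbonyl[methoxy(phenyl)methylidene]chromium F2, made from Cr(CO)6, PhLi and Me3OBF4, is heated with F1 (THF, 50 °C) to give 3-(1-hydroxy-4-methoxynaphthalen-2-yl)-2,2-dimethylpropyl acetate F3. Without isolation, F3 is oxidised with (NH4)2Ce(NO3)6 to 3-(1,4-dioxo-1,4-dihydronaphthalen-2-yl)-2,2-dimethylpropyl acetate F4. Nucleophilic epoxidation (H2O2, Na2CO3) gives 3-(2,3-epoxy-1,4-dioxo-1,2,3,4-tetrahydronaphthalen-2-yl)-2,2-dimethylpropyl acetate F5. Concentrated H2SO4 opens the epoxide to 3-(3-hydroxy-1,4-dioxo-1,4-dihydronaphthalen-2-yl)-2,2-dimethylpropyl acetate F6, and hydrolysis of the acetate with aqueous LiOH returns 17.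

Step 9. The acidic, chelating hydroxyquinone may sequester the ruthenium carbene, and homodimerisation of the dienol may outrun cross-coupling when the hindered methacrylate is the limiting partner. The fallback moves the metathesis to the simple fragment and joins the halves by esterification; it sets out from 24 (and uses 17 from step 6) and comes back at 25. Alcohol 24 is silylated (tBuMe2SiCl, imidazole) to (R)-tert-butyldimethyl[(3-methylidenehept-6-en-2-yl)oxy]silane F7. Cross-metathesis with methyl methacrylate in excess (same ruthenium catalyst) gives methyl (2E,7R)-7-(tert-butyldimethylsilyloxy)-2-methyl-6-methylideneoct-2-enoate F8. Saponification with LiOH gives (2E,7R)-7-(tert-butyldimethylsilyloxy)-2-methyl-6-methylideneoct-2-enoic acid F9. Yamaguchi esterification (2,4,6-trichlorobenzoyl chloride, Et3N; then 17, DMAP; bicarbonate work-up to cleave any enol ester) gives the 7-O-(tert-butyldimethylsilyl) ether of Rhinacanthin I F10. HF·pyridine then gives 25.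

Step 3. Oxygen transfer to the acetylide may stall in the aggregated dianion, and the ynol silyl ether may be lost by protodesilylation during isolation. The fallback is a Kowalski ester homologation; it sets out from 5 and comes back at 8. Alcohol 5 is silylated (iPr3SiCl, imidazole) to triisopropyl[(2,2-dimethylpent-4-yn-1-yl)oxy]silane F11. Oxidative cleavage of the terminal alkyne (RuCl3 cat., NaIO4) gives 3,3-dimethyl-4-(triisopropylsilyloxy)butanoic acid F12. Esterification (Me3SiCHN2, MeOH) gives methyl 3,3-dimethyl-4-(triisopropylsilyloxy)butanoate F13. Treatment with LiCHBr2 (from CH2Br2 and lithium 2,2,6,6-tetramethylpiperidide), then LiN(SiMe3)2 and n-BuLi, gives lithium 4,4-dimethyl-5-(triisopropylsilyloxy)pent-1-yn-1-olate F14, which is silylated with iPr3SiOTf to 8.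

**Further compounds**

F1 | step 5 | 2,2-dimethylpent-4-yn-1-yl acetate | CC(=O)OCC(C)(C)CC#C
F2 | step 5 | pentacarbonyl[methoxy(phenyl)methylidene]chromium | COC(c1ccccc1)=[Cr](=C=O)(=C=O)(=C=O)(=C=O)=C=O
F3 | step 5 | 3-(1-hydroxy-4-methoxynaphthalen-2-yl)-2,2-dimethylpropyl acetate | COc1cc(CC(C)(C)COC(C)=O)c(O)c2ccccc12
F4 | step 5 | 3-(1,4-dioxo-1,4-dihydronaphthalen-2-yl)-2,2-dimethylpropyl acetate | CC(=O)OCC(C)(C)CC1=CC(=O)c2ccccc2C1=O
F5 | step 5 | 3-(2,3-epoxy-1,4-dioxo-1,2,3,4-tetrahydronaphthalen-2-yl)-2,2-dimethylpropyl acetate | CC(=O)OCC(C)(C)CC12OC1C(=O)c1ccccc1C2=O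
F6 | step 5 | 3-(3-hydroxy-1,4-dioxo-1,4-dihydronaphthalen-2-yl)-2,2-dimethylpropyl acetate | CC(=O)OCC(C)(C)CC1=C(O)C(=O)c2ccccc2C1=O
F7 | step 9 | (R)-tert-butyldimethyl[(3-methylidenehept-6-en-2-yl)oxy]silane | C=CCCC(=C)[C@@H](C)O[Si](C)(C)C(C)(C)C
F8 | step 9 | methyl (2E,7R)-7-(tert-butyldimethylsilyloxy)-2-methyl-6-methylideneoct-2-enoate | C=C(CC/C=C(\C)C(=O)OC)[C@@H](C)O[Si](C)(C)C(C)(C)C
F9 | step 9 | (2E,7R)-7-(tert-butyldimethylsilyloxy)-2-methyl-6-methylideneoct-2-enoic acid | C=C(CC/C=C(\C)C(=O)O)[C@@H](C)O[Si](C)(C)C(C)(C)C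
F10 | step 9 | 7-O-(tert-butyldimethylsilyl) ether of Rhinacanthin I | C=C(CC/C=C(\C)C(=O)OCC(C)(C)CC1=C(O)C(=O)c2ccccc2C1=O)[C@@H](C)O[Si](C)(C)C(C)(C)C
F11 | step 3 | triisopropyl[(2,2-dimethylpent-4-yn-1-yl)oxy]silane | CC(C)[Si](OCC(C)(C)CC#C)(C(C)C)C(C)C
F12 | step 3 | 3,3-dimethyl-4-(triisopropylsilyloxy)butanoic acid | CC(C)[Si](OCC(C)(C)CC(=O)O)(C(C)C)C(C)C
F13 | step 3 | methyl 3,3-dimethyl-4-(triisopropylsilyloxy)butanoate | COC(=O)CC(C)(C)CO[Si](C(C)C)(C(C)C)C(C)C
F14 | step 3 | lithium 4,4-dimethyl-5-(triisopropylsilyloxy)pent-1-yn-1-olate | [Li]OC#CCC(C)(C)CO[Si](C(C)C)(C(C)C)C(C)C
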